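Take the easy step first, since you want a quick number: divide green's last reading by its charge. That gives 0.696.

| flask | starting material | catalyst | time |
|---|---|---|---|
| violet | 50.0 mM | 0.250 mM |  |
| green | 25.0 mM | 0.250 mM |  |
| teal | 50.0 mM | 0.500 mM |  |
| ochre | 100 mM | 0.250 mM |  |
| red | 50.0 mM | 0.250 mM | 24 h |

- violet run (time / h: [target] / mM): 1.5: 1.4; 3.0: 2.8; 4.5: 5.5; 6.0: 8.9; 7.5: 12.1; 9.0: 15.2; 10: 18.2; 12: 21.4
- green run (time / h: [target] / mM): 1.5: 1.9; 3.0: 4.7; 4.5: 7.4; 6.0: 11.3; 7.5: 14.9; 9.0: 16.7; 10: 17.6; 12: 17.4
- teal run (time / h: [target] / mM): 1.5: 5.6; 3.0: 13.7; 4.5: 26.1; 6.0: 31.4; 7.5: 31.8; 9.0: 32.1; 10: 31.9; 12: 31.8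
- ochre run (time / h: [target] / mM): 1.5: 0.9; 3.0: 2.3; 4.5: 4.8; 6.0: 7.1; 7.5: 9.6; 9.0: 13.3; 10: 15.6; 12: 21.2

(readings scatter by 0.3 mM)

- Overall: starting material -> target, with catalyst as catalyst.
- Constant volume, constant temperature.
- The analysis sees a species whether free or bound.
- An order is taken over about fifteen percent of the charge, up and down.

1. reaction order in [catalyst] at the outset, round the charge of the violet run, defined at two percent of the starting material turned into target
2. reaction order in [starting material] at the outset, round the charge of the violet run, defined at two percent of the starting material turned into target (one fixed amount of target, the same in the runs compared)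
3. target in the red run at 24 h, as a share of the starting material charged

1. Read the orders from the time each flask takes to reach about the same amount of target. Teal reads 5.6 mM at 1.5 h and violet reads 5.5 mM at 4.5 h, which gives 1.58 in catalyst. Green reads 4.7 mM at 3.0 h and ochre reads 4.8 mM at 4.5 h, which gives −0.292 in starting material. These amounts lie past the two percent asked, and the charges compared lie far apart, so treat both orders as rough.

2. Compare the stops. Green stands level at 17.6 mM and 17.4 mM. Teal makes target at 5.73 mM h⁻¹, faster than green's 2.00 mM h⁻¹. Yet teal's last reading is a lower share of its charge, 0.636. So assume the charge also wastes itself, at second order.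

3. Integrate that loss alone. With loss constant a, charge S and time t, the surviving share is 1/(1+aSt).

4. Let target grow at a steady rate r to a share y, so t = yS/r. Stop the flask, crudely, where y equals the surviving share. Then y + xy² = 1, with x = aS²/r.

5. Rearrange: x is the share not made over the square of the share made. Green gives 0.628, its waste number.

6. Scale to the red run, which repeats violet's charge. Multiply by the squared charge ratio and by green's rate over violet's 2.07 mM h⁻¹. This gives x = 2.43. Solving for y, I commit to 0.468. At violet's rate this estimated stop falls at 11.3 h, earlier than 24 h, so take it as the red run's share at 24 h.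

7. The forecast says 1.9, −0.5 and 79 %, on the ground that “Catalyst seems to die once starting material falls to about 30–36 times the catalyst”.

The flask gives 1.5, −0.36 and 43.4 %.

    catalyst + starting material ⇌ catalyst-substrate complex, settled at all times (215.0 M⁻¹)
    catalyst-substrate complex + catalyst → target + 2 catalyst (1.418 × 10⁵ M⁻¹ h⁻¹)
    2 starting material → homo dimer (2.480 M⁻¹ h⁻¹)
    starting material + target → 2 target (3.636 M⁻¹ h⁻¹)

The loss of starting material to homo dimer moves the readings by 28 times the scatter, as a root mean square. The red run's own waste number is 3.00, against my 2.43. Now scale green's number to teal, by the squared charge ratio and by green's rate over teal's. That gives x = 0.876 and a stop at 0.641. Teal's last reading stands at 0.636 of its charge.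

The readings are calculated with made-up constants; scatter was added.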